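A small charge of reagent E, 0.30 equiv in the elm run, already shows the clock of this reaction, in which substrate X and catalyst L give product Z.

| setting | elm | oak | maple | flask |
|---|---|---|---|---|
| X | 21 mM | 21 mM | 21 mM | 21 mM |
| E | 0.30 equiv | 0.45 equiv | 0.60 equiv | 0.600 equiv |
| L | 15 mol% | 15 mol% | 30 mol% | 15 mol% |
| remark | run made earlier | run made earlier | run made earlier |  |

| elm: time / min | elm: Z / % | oak: time / min | oak: Z / % | maple: time / min | maple: Z / % |
|---|---|---|---|---|---|
| 0.250 | 11 | 0.667 | 30 | 0.667 | 46 |
| 0.417 | 17 | 1.33 | 36 | 1.33 | 50 |
| 0.833 | 25 | 2.00 | 40 | 2.00 | 48 |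
| 1.50 | 27 | 2.50 | 40 | 2.50 | 53 |
| 3.00 | 27 | 3.00 | 39 | 3.00 | 49 |

(scatter of a reading: 1.5 percentage points)

- the numbers in the tables scatter with a standard deviation of 1.5 percentage points

1. factor on the rate of making Z when 30 % of the X are converted if E is charged twice over
2. factor on the rate when 30 % of the X are converted if L is charged at 1.5 mol% instead

- **First instants.** Plateaus follow E, so E is the limiting reagent, and the gap to the plateau measures the E still to react. Oak's first reading gives a decay constant k of 2.08 min⁻¹, and elm's gives 2.09 min⁻¹. The decay thus reads as pseudo-first-order in E, and these readings give the half-life of E at 15 mol% L, ln(2)/k: 0.334 min.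
- **Middle.** If each converted X takes one E, the new flask has half of its E left at 30 % conversion. That point should come after one half-life, at a rate of 13.1 mM min⁻¹. Doubling E leaves 3.00 times as much E there, which is this reckoning's factor.
- **End.** Oak is flat by 2.00 min, 5.99 half-lives in, so the new flask should be flat by then too. Maple, with twice the L, reads k = 3.79 min⁻¹. Maple also differs from oak in E, so if k does not depend on the E charge, that noisy reading implies an order in L of 0.865 and a factor of 0.136 at 1.5 mol%.
- **Forecast.** It gives 3.3 and 0.11, holding that the “Approach to plateau looks first-order in remaining E”. Both numbers differ from the reckoning here.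
- **Result.** The simulation gives 2.60 and 0.147. The flask reaches 30 % conversion at 0.324 min, with a rate of 11.8 mM min⁻¹.

    X + J → Q (k = 51.0 M⁻¹ s⁻¹)
    D → J (k = 21.0 s⁻¹)
    2 L ⇌ G, settled at all times (K = 430 M⁻¹)
    E + L ⇌ D (K = 1900 M⁻¹, k = 33.0 M⁻¹ s⁻¹)
    Q ⇌ L + Z (K = 0.00770 M, k = 11.0 s⁻¹)

- **Second flask.** The half-life 0.334 min read from the runs stands beside the flask's 0.324 min to 30 % conversion. At 1.5 mol%, the simulated factor gives a rate of 1.74 mM min⁻¹ at 30 % conversion; with half the E charge taken as left there, the half-life of E comes to 2.51 min. That is shorter than the 3.70 min that strict first order in L gives from the flask's own rate. Part of the reason is the joining of two L to G: without it, the apparent order in L at 30 % conversion rises from 0.68 to 0.91.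

(The readings are calculated on assumed constants; noise was put on by code.)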